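The disconnection on which the route rests is the C4a–C5 bond of ring A. Ring C, with its C2 aryl group, its C3 oxygen and the C8a–C8 bond, is a 4-pyranone grown from kojic acid. C8, C7, C6 and C5 are carried as an open keto acetal chain that already holds the three ring A oxygens in their final positions. The key step exploits the enol-ether-like pyranone carbon C4a, which can reach the acetal carbon C5 through a six-membered transition state. Acid joins the two carbons and expels two molecules of methanol, so ring A is closed and aromatised in one operation. The precursor is 3-methoxy-2-(4-methoxyphenyl)-6-(1,3,4,4-tetramethoxy-2-oxobutyl)-4H-pyran-4-one.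

Key step: step 6

Remark on numbering and stereochemistry: flavone numbering (O1, C2, C3, C4, C4a, C5 to C8, C8a) is used for the corresponding atoms of every intermediate. The target has no stereocentre, so 9, 10, 12 and 13 are carried as racemates or diastereomer mixtures, which step 6 converges.

Step 1
Reactants: 1 kojic acid (5-hydroxy-2-(hydroxymethyl)-4H-pyran-4-one)
Product: 2 2-bromo-3-hydroxy-6-(hydroxymethyl)-4H-pyran-4-one (6-bromokojic acid)
Conditions: NBS (1.05 equiv), DMF, 0 °C → rt
Reagents that add atoms: N-bromosuccinimide, O=C1CCC(=O)N1Br
Why: Electrophilic bromination of the phenol-like enol should occur at the only free carbon ortho to the hydroxyl (C6 of kojic acid, the future C2), the site at which kojic acid also undergoes Mannich and azo coupling reactions.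

Step 2
Reactants: 2 2-bromo-3-hydroxy-6-(hydroxymethyl)-4H-pyran-4-one
Product: 4 2-bromo-3-methoxy-6-(methoxymethyl)-4H-pyran-4-one, via monomethyl ether 3 (not isolated)
Conditions: MeI (excess), Ag2O (3 equiv), DMF, rt → 40 °C, dark
Reagents that add atoms: iodomethane, CI
Why: Purdie–Kuhn methylation etherifies first the acidic enol and then the primary alcohol without ever generating a free alkoxide, so the β-bromo enone, which alkoxides would attack by addition–elimination, should stay intact.

Step 3
Reactants: 4 2-bromo-3-methoxy-6-(methoxymethyl)-4H-pyran-4-one; 5 4-methoxyphenylboronic acid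
Product: 6 3-methoxy-2-(4-methoxyphenyl)-6-(methoxymethyl)-4H-pyran-4-one
Conditions: 5 (1.3 equiv), Pd(PPh3)4 (5 mol %), K3PO4 (2 equiv), 1,4-dioxane/H2O 9:1, 85 °C
Reagents that add atoms: none
Why: Suzuki–Miyaura coupling should be easy because the C2–Br bond is that of a vinylogous acyl bromide and adds quickly to zerovalent palladium, while the mild phosphate base limits displacement of bromide by hydroxide.

Step 4
Reactants: 7 methyl methoxyacetate
Product: 10 methyl 2,3,3-trimethoxypropanoate (racemic), via sodium enolate 8 (not isolated), via formyl ester 9 (not isolated)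
Conditions: HCO2Me (1.5 equiv), NaOMe (1.1 equiv), THF, 0 °C → rt; then HCl in MeOH, HC(OMe)3, 0 °C → rt
Reagents that add atoms: methyl formate, COC=O; trimethyl orthoformate, COC(OC)OC (methanol, CO, the co-solvent, exchanges with it)
Why: A crossed Claisen formylation (methyl formate cannot enolise and the stabilised enolate 8 pulls the equilibrium) is followed by acid-catalysed acetalisation of the liberated aldehyde 9 with the orthoformate; the stereocentre at C2 forms as a racemate and is later destroyed.

Step 5
Reactants: 6 3-methoxy-2-(4-methoxyphenyl)-6-(methoxymethyl)-4H-pyran-4-one; 10 methyl 2,3,3-trimethoxypropanoate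
Product: 12 3-methoxy-2-(4-methoxyphenyl)-6-(1,3,4,4-tetramethoxy-2-oxobutyl)-4H-pyran-4-one (mixture of diastereomers), via lithium dienolate 11 (not isolated)
Conditions: 10 (1.5 equiv), THF, −78 °C; LiN(SiMe3)2 (2.2 equiv) added slowly; −78 → −40 °C; aq. NH4Cl
Reagents that add atoms: none
Why: Lateral deprotonation of the 6-alkyl group gives the cross-conjugated dienolate 11, which undergoes Claisen-type C-acylation at the exocyclic carbon by the activated α-alkoxy ester; the second equivalent of base stores the product as its C8 enolate, which also shields C6–H and the acetal from elimination, and the new stereocentre at C8 is uncontrolled and irrelevant.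

Step 6
Reactants: 12 3-methoxy-2-(4-methoxyphenyl)-6-(1,3,4,4-tetramethoxy-2-oxobutyl)-4H-pyran-4-one
Product: 15 7-hydroxy-3,6,8-trimethoxy-2-(4-methoxyphenyl)-4H-chromen-4-one, via cyclised ketone 13 (not isolated), via keto tautomer 14 (not isolated)
Conditions: MsOH (3 equiv), CH2Cl2 (0.02 M), 0 °C → 40 °C
Reagents that add atoms: none
Why: Proposed new method: MsOH ionises the dimethyl acetal of 12 to an oxocarbenium ion at C5, which is attacked by C4a, the α-carbon of the ring's vinylogous ester and, once the acidic C8–H is lost, an enol carbon of the 2-alkylidene-2H-pyran-4-ol tautomer, to give 13; β-elimination of methanol across C5–C6 then gives enone 14, whose C8–H shifts to the C7 oxygen to leave phenol 15. The closest known reactions are acid-mediated acetal cyclodehydrations onto electron-rich π-systems (Pomeranz–Fritsch and Bradsher cyclisations) and biomimetic aldol condensation–aromatisations of polyketone chains, but a 4-pyranone ring carbon has not been shown as the nucleophile in such a benzannulation. Ring A closes in a 6-exo-trig mode at the oxocarbenium carbon with the nucleophilic C4a=C8a bond inside the new ring (enol-endo), a favoured geometry. No stereocentre survives, since those at C6 and C8 of 12 and the new one at C5 of 13 are all erased on aromatisation, so the diastereomer mixture should converge on one product. The step needs C–C closure at C4a to win over β-elimination and intermolecular condensation; C4a is the only nucleophilic carbon that can reach C5 through a six-membered ring (C8 would give a four-membered ring and the anisyl ring is remote), the β-methoxy enone formed by elimination stays electrophilic at the same carbon and feeds the same closure, aromatisation is irreversible, and high dilution suppresses oligomers. The oxygenation pattern is fixed by the chain, because only the C5 methoxy group is β to the C7 ketone and can be expelled, which leaves 6-OMe, 7-OH and 8-OMe.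

Step 7
Reactants: 15 7-hydroxy-3,6,8-trimethoxy-2-(4-methoxyphenyl)-4H-chromen-4-one
Product: 16 auranetin (3,6,7,8-tetramethoxy-2-(4-methoxyphenyl)-4H-chromen-4-one)
Conditions: MeI (3 equiv), K2CO3 (3 equiv), acetone, reflux
Reagents that add atoms: iodomethane, CI
Why: Williamson O-methylation of the acidic 7-hydroxyl, the only free OH in the molecule, should be clean with the small electrophile despite the two flanking methoxy groups.

Compound list
1 | kojic acid (5-hydroxy-2-(hydroxymethyl)-4H-pyran-4-one) | OCc1cc(=O)c(O)co1 | starting material
2 | 2-bromo-3-hydroxy-6-(hydroxymethyl)-4H-pyran-4-one (6-bromokojic acid) | OCc1cc(=O)c(O)c(Br)o1 | intermediate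
3 | 2-bromo-6-(hydroxymethyl)-3-methoxy-4H-pyran-4-one | OCc1cc(=O)c(OC)c(Br)o1 | intermediate
4 | 2-bromo-3-methoxy-6-(methoxymethyl)-4H-pyran-4-one | COCc1cc(=O)c(OC)c(Br)o1 | intermediate
5 | 4-methoxyphenylboronic acid | COc1ccc(B(O)O)cc1 | starting material
6 | 3-methoxy-2-(4-methoxyphenyl)-6-(methoxymethyl)-4H-pyran-4-one | COCc1cc(=O)c(OC)c(-c2ccc(OC)cc2)o1 | intermediate
7 | methyl methoxyacetate | COCC(=O)OC | starting material
8 | sodium 2,3-dimethoxy-3-oxoprop-1-en-1-olate | [Na+].[O-]C=C(OC)C(=O)OC | intermediate
9 | methyl 2-methoxy-3-oxopropanoate (racemic, in equilibrium with its enol) | COC(C=O)C(=O)OC | intermediate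
10 | methyl 2,3,3-trimethoxypropanoate (racemic) | COC(OC)C(OC)C(=O)OC | intermediate
11 | lithium 3-methoxy-6-(methoxymethylidene)-2-(4-methoxyphenyl)-6H-pyran-4-olate | [Li+].[O-]C1=CC(=COC)OC(c2ccc(OC)cc2)=C1OC | intermediate
12 | 3-methoxy-2-(4-methoxyphenyl)-6-(1,3,4,4-tetramethoxy-2-oxobutyl)-4H-pyran-4-one (mixture of diastereomers) | COc1ccc(-c2oc(C(OC)C(=O)C(OC)C(OC)OC)cc(=O)c2OC)cc1 | intermediate
13 | 3,5,6,8-tetramethoxy-2-(4-methoxyphenyl)-5,6-dihydro-4H-chromene-4,7(8H)-dione (mixture of diastereomers) | COc1ccc(-c2oc3c(c(=O)c2OC)C(OC)C(OC)C(=O)C3OC)cc1 | intermediate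
14 | 3,6,8-trimethoxy-2-(4-methoxyphenyl)-4H-chromene-4,7(8H)-dione (racemic) | COc1ccc(-c2oc3c(c(=O)c2OC)C=C(OC)C(=O)C3OC)cc1 | intermediate
15 | 7-hydroxy-3,6,8-trimethoxy-2-(4-methoxyphenyl)-4H-chromen-4-one | COc1ccc(-c2oc3c(OC)c(O)c(OC)cc3c(=O)c2OC)cc1 | intermediate
16 | auranetin (3,6,7,8-tetramethoxy-2-(4-methoxyphenyl)-4H-chromen-4-one) | COc1ccc(-c2oc3c(OC)c(OC)c(OC)cc3c(=O)c2OC)cc1 | target

Total step count: 7. Longest linear sequence: 6 (steps 1, 2, 3, 5, 6, 7).

Steps most likely to fail

1. Step 6. In strong acid the pyranone is largely O-protonated and may be too poor a nucleophile, so the ionised chain could oligomerise or fragment between C7 and C8 before ring A closes. The fallback builds ring C last on a preformed ring A by known chemistry. It sets out from methyl methoxyacetate 7, which is saponified (NaOH, H2O/MeOH, then HCl) to methoxyacetic acid F1. F1 should acylate commercial 2,3,4-trimethoxyphenol ortho to the hydroxyl (BF3·OEt2, 80 °C, Friedel–Crafts acylation with Fries-type ortho direction) to give 1-(2-hydroxy-3,4,5-trimethoxyphenyl)-2-methoxyethan-1-one F2. Allan–Robinson condensation of F2 with 4-methoxybenzoic anhydride and sodium 4-methoxybenzoate (170–180 °C, then brief KOH in aqueous EtOH) should give the 3-methoxyflavone directly. The fallback returns to the route at auranetin 16.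

2. Step 5. Free base may deprotonate ester 10 at C2 and trigger loss of methoxide, or the dienolate may be quenched by proton transfer, so that acylation stalls. The fallback replaces the Claisen condensation by an aldol addition and oxidation, and sets out from 6 and 10. Ester 10 is reduced (iBu2AlH, CH2Cl2, −78 °C) to 2,3,3-trimethoxypropanal F3, used crude. Dienolate 11, made from 6 with one equivalent of LiN(SiMe3)2 at −78 °C, should add to F3 to give 6-(2-hydroxy-1,3,4,4-tetramethoxybutyl)-3-methoxy-2-(4-methoxyphenyl)-4H-pyran-4-one F4; no excess base is needed because the alkoxide product is not acidic. Dess–Martin oxidation of F4 (CH2Cl2, NaHCO3, rt) returns to the route at 12.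

3. Step 2. Etherification of the primary alcohol may be slow under Ag2O, and forcing it with stronger base would expose the C–Br bond to displacement by alkoxide. The fallback removes the bromide before the alcohol is methylated and sets out from 2. K2CO3 and MeI in acetone should methylate only the acidic enol and give 3, which is isolated. Suzuki–Miyaura coupling of 3 with 5 (Pd(PPh3)4, K3PO4, dioxane/H2O) gives 6-(hydroxymethyl)-3-methoxy-2-(4-methoxyphenyl)-4H-pyran-4-one F5. NaH and MeI in THF at 0 °C then methylate the primary alcohol and return to the route at 6.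

Further compounds
F1 | step 6 | methoxyacetic acid | COCC(=O)O
F2 | step 6 | 1-(2-hydroxy-3,4,5-trimethoxyphenyl)-2-methoxyethan-1-one | COCC(=O)c1cc(OC)c(OC)c(OC)c1O
F3 | step 5 | 2,3,3-trimethoxypropanal (racemic) | COC(OC)C(OC)C=O
F4 | step 5 | 6-(2-hydroxy-1,3,4,4-tetramethoxybutyl)-3-methoxy-2-(4-methoxyphenyl)-4H-pyran-4-one (mixture of diastereomers) | COc1ccc(-c2oc(C(OC)C(O)C(OC)C(OC)OC)cc(=O)c2OC)cc1
F5 | step 2 | 6-(hydroxymethyl)-3-methoxy-2-(4-methoxyphenyl)-4H-pyran-4-one | OCc1cc(=O)c(OC)c(-c2ccc(OC)cc2)o1
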